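**Assumptions:** The target SMILES has no stereocentre (docosyl 2,3-dihydroxybenzoate is achiral), so no stereocontrol is needed. The route has one step, so only that step can be listed as a risk, with one fallback.

## Retrosynthetic overview
1. The only disconnection is the ester O–C(alkyl) bond, giving a 2,3-dihydroxybenzoate carboxylate and a C22 primary alkyl electrophile.
2. No ring is formed; the catechol-bearing benzene ring is bought intact as 2,3-dihydroxybenzoic acid.
3. Chemoselectivity rests on pKa: bicarbonate ionises only the CO2H (pKa about 3), not the phenols (pKa 10 or higher), so no protecting groups are used.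

## Route

Step 1
Reactants: 1 2,3-dihydroxybenzoic acid; 2 1-bromodocosane
Product: 4 Gentiside J (docosyl 2,3-dihydroxybenzoate), via potassium carboxylate 3 (not isolated)
Conditions: KHCO3 (1.3 equiv), 1 (1.2 equiv), 2 (1.0 equiv), DMF, N2, 60 °C, 16 h; dilute HCl/EtOAc work-up, aq. NaHCO3 wash, recrystallisation
Reagents that add atoms: none
Why: Bicarbonate deprotonates only the carboxylic acid, so the carboxylate is the sole nucleophile in an SN2 O-alkylation of the primary bromide (carboxylate alkylation), and no stereocentre is formed.

## Compound list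
1 | 2,3-dihydroxybenzoic acid | OC(=O)c1cccc(O)c1O | starting material
2 | 1-bromodocosane (n-C22H45Br) | CCCCCCCCCCCCCCCCCCCCCCBr | starting material
3 | potassium 2,3-dihydroxybenzoate | [K+].[O-]C(=O)c1cccc(O)c1O | intermediate
4 | Gentiside J, docosyl 2,3-dihydroxybenzoate | CCCCCCCCCCCCCCCCCCCCCCOC(=O)c1cccc(O)c1O | target

## Summary
Total step count: 1
Longest linear sequence: 1

Steps most likely to fail: the route has only step 1, so it is the only entry.

Step 1 could fail in three ways. A phenol (mainly the 3-OH) may be alkylated alongside the carboxylate. The waxy C22 bromide may react slowly in DMF. The free catechol may air-oxidise under basic conditions.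

The fallback sets out from compound 1 and returns to the route at compound 4. It masks the catechol and forms the ester by acyl activation instead of SN2:
- Compound 1 is perbenzylated (BnBr 3.5 equiv, K2CO3, DMF, 60 °C) to benzyl 2,3-bis(benzyloxy)benzoate F1.
- The benzyl ester is saponified (NaOH, MeOH/THF/H2O, reflux; then HCl) to 2,3-bis(benzyloxy)benzoic acid F2.
- Steglich esterification with commercial 1-docosanol (CCCCCCCCCCCCCCCCCCCCCCO; EDC·HCl, DMAP, CH2Cl2, rt) gives docosyl 2,3-bis(benzyloxy)benzoate F3.
- Hydrogenolysis of both benzyl ethers (H2 1 atm, 10% Pd/C, EtOAc/THF, rt) gives 4; the alkyl ester is untouched.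

## Further compounds
F1 | step 1 | benzyl 2,3-bis(benzyloxy)benzoate | O=C(OCc1ccccc1)c1cccc(OCc2ccccc2)c1OCc1ccccc1
F2 | step 1 | 2,3-bis(benzyloxy)benzoic acid | OC(=O)c1cccc(OCc2ccccc2)c1OCc1ccccc1
F3 | step 1 | docosyl 2,3-bis(benzyloxy)benzoate | CCCCCCCCCCCCCCCCCCCCCCOC(=O)c1cccc(OCc2ccccc2)c1OCc1ccccc1
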